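Set the clock aside and follow how far Q has gone, not how long it has stood.

Q 1.0 mM; D 3.00 mM; time 2.5 min

    Q + D → Q.D (k1 = 9.7 L mol⁻¹ s⁻¹)
    D + Q.D → D.Q.D (k2 = 3.6 L mol⁻¹ s⁻¹)
    D.Q.D → X (k3 = 0.014 s⁻¹)
    X → G (k4 = 0.016 s⁻¹)

* the state of affairs at 2.5 min: stopped, and by what, or still going (it is still moving / D has run out first / all of Q has reacted)
* the G standing at 2.5 min, as a percentage of the Q charged
* the Q.D standing at 2.5 min, as a percentage of the Q charged

- the reaction counts as stopped when no species that holds the Q changes by six tenths of a point or more over the second half of the time
- run time (flask): 2.5 min

Steps 1 and 2 both carry [D] as a factor, so in the ratio of their rates [D] cancels. What remains is 0.371, k2 over k1: call it s, the selectivity factor. It gives one curve, the same for this flask and for its neighbour with more Q: with q the share of Q left, the share of Q.D is (q^s − q) divided by (one minus s). [D] sets how fast a flask moves along that curve, not its shape.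

So I need [D]. Each Q takes one D to become Q.D and two to get past it, so [D] equals the margin, plus twice [Q], plus [Q.D]. The margin is the D charged less twice the Q charged, here 1.00 mM. The neighbouring flask has the same D but 1.7 mM of Q, and its margin of −0.400 mM is lower than this flask's. So in that neighbouring flask I expect [D] to sink further and Q to get less far along the same curve in the same time.

For this flask I take q as exp(−k1[D]t) with [D] as charged, then correct [D] to the mean of its start and its end by the balance:

| [D] used | Q left | Q.D |
|---|---|---|
| 3.00 mM | 1.27% | 29.4% |
| 2.16 mM | 4.32% | 42.7% |

I commit to the second row. With that much Q.D and [D] near 1.51 mM, I expect the flask still moving. My reckoning gives no figure for G.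

The forecast puts Q.D at 44.9%, higher than my figure, and G at 15.5%, judges it is still moving, and notes “so D has not run out”.

The flask gives 44.9% of Q.D and 15.6% of G: it is still moving. Q.D is being made more slowly than it is used up, at 0.315 of that rate. Q stands at 5.25%, more than my 4.32%, and the curve with s turns that reading into 44.9% of Q.D. That reading of Q corresponds to a mean [D] of 2.03 mM, lower than the 2.16 mM I used.

In the neighbouring flask with 1.7 mM of Q, Q stands at 10.9% after 2.50 min, and the curve gives 52.5% of Q.D. The computed run of that neighbouring flask with 1.7 mM of Q gives 52.6%.

(The rate constants belong to no real substance; the result is computed.)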